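## The problem

The target is a tetrahydropyran (numbered O1, C2–C6) with four equatorial substituents: a 4-hydroxyphenyl group on C2, a diarylheptenol arm on C3 (side chain C1'–C7'), the methoxy-dihydroxyphenyl ring of a chalcone (ring A) on C4 and a 4-hydroxyphenethyl group (C7, C8) on C6. Six stereocentres must be fixed: C2, C3, C4 and C6 on the ring, the exocyclic methine C1' and the carbinol C5'. The ring centres can help each other. C2 can be set last by axial hydride delivery to a ring oxocarbenium ion. C3 stays enolisable while C2 is a carbonyl carbon, so it can settle trans to C4. C1' and C5' lie outside the ring and need reagent control, and C4 and C6 are separated by a CH2 group. C6 and C5' are both (S) carbinol carbons flanked by an arylethyl group and an allylic CH2, so one building block can serve both. The molecule tolerates little: the 2'-hydroxychalcone closes to a flavanone in acid or base and accepts nucleophiles, there are seven phenols, an (E)-alkene sits next to a doubly activated C1'–H, and the benzylic ether at C2 can ionise. Hydrogenolysis, strong Lewis acids and strong base are therefore excluded at the end. The enabling feature is that C4 is benzylic to the ring A carbon that lies between two phenolic oxygens and para to the methoxy group. C4 and that carbon can become the exocyclic C=C of an ortho-quinone methide, and one flanking phenol oxygen can be tied to C2 as an aryl lactone.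

## Retrosynthesis

**Unmasking (37 from 36).** Only O–CH2OMe bonds are cut. All seven phenols are carried as MOM ethers because these survive fluoride, carbene, organolithium, silane and metathesis conditions and fall together in mild acid. Aryl silyl ethers would not survive the fluoride of the key step, and benzyl ethers cannot be removed beside two alkenes. The C5' alcohol is left free. The forward step must remove seven acetals without closing the hydroxychalcone.

**Side chain (36 from 35 and 4).** The C2'=C3' bond is cut by cross-metathesis. An olefination would need an epimerisable α-aryl aldehyde at C1'. The cut removes C5' and one aryl group, and the partner 4 is the alcohol that also supplies C6. The forward reaction must be (E)-selective on a branched terminal alkene and leave the chalcone alkene alone.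

**Chalcone (35 from 33 and 18; 33 from 32).** The ring A–carbonyl bond is cut. In 32 ring A is a symmetric 1,3,5-trioxygenated arene whose two free positions are equivalent, so iodination to 33 is unambiguous. Lithium exchange and acylation with Weinreb amide 18 make the enone in one C–C bond formation. Friedel–Crafts acylation would need a Lewis acid that strips MOM groups, and acetylation followed by aldol condensation costs one more step on the main line.

**C2 (32 from 31; 31 from 28 and 30).** The C2–aryl and C2–H bonds are cut. Aryllithium 30, made from bromide 29, adds to δ-lactone 28 to give lactol 31. Silane reduction of the derived oxocarbenium ion sets C2 from the three existing ring centres. This removes one stereocentre and one aryl group.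

**Acyl transfer (28 from 27; 27 from 26).** O1–C2 is cut and C2 is reconnected to the ring A oxygen. Opening dihydrocoumarin 26 directly with 30 would give an acyclic enolisable ketone beside a free phenol, which can close a chroman. Letting the C6 oxygen take the acyl group instead forms the tetrahydropyran skeleton at once and keeps C3 in a ring whose preferred arrangement is the desired all-equatorial one. It also frees the ring A phenol for MOM protection, which makes ring A symmetric for the later iodination. The forward step is a desilylation followed by intramolecular transesterification.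

**Key disconnection (26 from 15 and 24).** C3–C4 and the aryl O–C2 bond are cut. The dihydrocoumarin falls into a ring A benzylic acetate 15 and an acyl imidazole 24 of similar size. The forward reaction must generate the quinone methide 25 from 15, join it to the carbene-bound enolate of 24 and set C4 relative to C6 and C1'.

**Quinone methide precursor (15 from 13; 13 from 12; 12 from 11; 11 from 10; 10 from 8 and 6).** The ring A–C4 bond is cut. Lithiation of the symmetric arene 8 between its two acetal oxygens (aryllithium 9) fixes the regiochemistry, and aldehyde 6 brings C6 with its configuration. The two ring A oxygens must then differ: one silyl ether as the fluoride trigger and one MOM ether. A second fluoride-labile group would give a phenoxide-substituted, deactivated methide. The difference is introduced at ketone 11 by chelation-assisted loss of one MOM group. An aldol route from a ring A aldehyde was set aside because C6 would have to be created on a ketone flanked by two CH2 groups and a 1,3-diol would have to be differentiated.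

**Chiral building block (6 from 5; 5 from 4; 4 from 3; 3 from 2; 2 from 1).** The alkene of 5 is cleaved to the aldehyde carbon C4, and the allyl–carbinol bond of 4 is cut back to aldehyde 3. One asymmetric allylboration therefore serves both C6 and C5'.

**Acyl imidazole and Weinreb amide (24 from 23, 22, 21, 20, 19, 17, 16; 18 from 17).** The bond between C1' and the future C3 is cut. An iridium-catalysed branched allylic alkylation of cinnamyl carbonate 20 with a stabilised carbon nucleophile sets C1' in 21. Decarboxylation and hydrolysis give acid 23. The MOM ester 17, made from 4-hydroxycinnamic acid 16, also gives Weinreb amide 18 in one step.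

## Roads not taken

**Alternative 1:** Ring A is made last by a biomimetic Claisen folding. A linear ester–ketone–enol ether–ketone chain on C4 is closed by base and aromatises to the acetophenone A1. The merits are real: the acetyl and methoxy groups are placed by construction, ring A needs no protection, and A1 is one condensation and one deprotection from the target. In this respect it is better than the chosen plan, which spends steps 25 and 26 and some protecting-group traffic (steps 9, 10, 22) on ring A. Its weak points are these. Before the folding C4 is not benzylic, so the C3–C4 bond and all four ring centres must be made without the activation that ring A offers. The polycarbonyl chain can fold in other ways (aldol closure to the isomeric resorcinol, O-acylation to a pyranone). The chain must also be built and masked in a long linear sequence on an advanced intermediate. The chosen plan sets against it a convergent union of two fragments of similar size in which ring A is used, not postponed.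

**Alternative 2:** The ring is closed from the C6 side by a reductive Prins reaction. An α-acetoxy ether ionises to the O1=C6 oxocarbenium ion, a 1,1-disubstituted ring A alkene forms C5–C6, and a silane reduces the C4 cation to give A2. One step makes the ring and sets C4 and C6, and the tertiary benzylic cation is well stabilised. Counted from the cyclisation substrate it is shorter than the chosen plan. Its weak points are these. C2, C3 and C1' must already stand in an acyclic precursor as a contiguous triad. The oxocarbenium ion is set up for 2-oxonia-Cope rearrangement, which the electron-rich aryl group at C2 favours and which would scramble C2 and C3. Hydride must reach the C4 cation from the axial side past two ortho silyloxy groups. Five aryl silyl ethers must also survive the Lewis acid. The chosen plan sets each centre in a separate event of known type and can repair C3.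

**Alternative 3:** A chiral iridium allyl complex formed from the racemic carbinol A4 is attacked by C3 of an (E)-styrene, and the C2 benzylic cation is trapped by the C6 oxygen to give A3. This is the most convergent road. It sets C1', C3 and C2 in one catalytic step and would be the shortest, and in step count it is better than the chosen plan. Its weak points are these. An unactivated 1,2-disubstituted styrene is asked to act as an intermolecular nucleophile towards the allyl complex. The styrene substrate must already carry C4 and C6 in the right relationship, which is the problem the chosen key step solves. Ring A and the oxyphenyl rings compete as Friedel–Crafts nucleophiles. C3 and C2 are controlled only by the closing conformation. The chosen plan sets against it a key step of an established reaction class and independent control points.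

Key step: step 20

Assumption: the phosphoramidite antipode named in step 16 is taken to give (S)-21 and the triazolium antipode named in step 20 to give (3R,4R)-26; if either sense is opposite, its mirror image is used and nothing else changes.

Assumption: 1-bromo-4-(methoxymethoxy)benzene (29) is taken as a catalogue compound; it is otherwise one MOM protection from 4-bromophenol.

## Route

Step 1
Reactants: 1 methyl 3-(4-hydroxyphenyl)propanoate
Product: 2 methyl 3-[4-(methoxymethoxy)phenyl]propanoate
Conditions: MOMCl, i-Pr2NEt, CH2Cl2, 0 °C to rt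
Reagents that add atoms: chloromethyl methyl ether, COCCl
Why: O-alkylation of the phenol to the acetal ether (MOM protection); this group survives hydride, organolithium, fluoride and carbene conditions and is removed at the end with mild acid.

Step 2
Reactants: 2 methyl 3-[4-(methoxymethoxy)phenyl]propanoate
Product: 3 3-[4-(methoxymethoxy)phenyl]propanal
Conditions: i-Bu2AlH (1.1 equiv), CH2Cl2, −78 °C; aq. potassium sodium tartrate
Reagents that add atoms: none
Why: Partial reduction of the methyl ester, which stops at the aluminium hemiacetal at low temperature.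

Step 3
Reactants: 3 3-[4-(methoxymethoxy)phenyl]propanal
Product: 4 (3S)-1-[4-(methoxymethoxy)phenyl]hex-5-en-3-ol
Conditions: (+)-Ipc2B(allyl) (from (−)-α-pinene), Et2O, −78 °C; then NaOH, H2O2
Reagents that add atoms: (+)-B-allyldiisopinocampheylborane, C=CCB(C1CC2CC(C1C)C2(C)C)C1CC2CC(C1C)C2(C)C (configuration of the reagent from (−)-α-pinene)
Why: Brown allylboration through a chair transition state; with unbranched aldehydes the reagent from (−)-α-pinene gives the (S)-homoallylic alcohol. This one alcohol is the source of both C6 (via steps 4, 5) and C5' (step 27).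

Step 4
Reactants: 4 (3S)-1-[4-(methoxymethoxy)phenyl]hex-5-en-3-ol
Product: 5 tert-butyl({(3S)-1-[4-(methoxymethoxy)phenyl]hex-5-en-3-yl}oxy)dimethylsilane
Conditions: TBSCl, imidazole, DMF, rt
Reagents that add atoms: tert-butyldimethylsilyl chloride, CC(C)(C)[Si](C)(C)Cl
Why: Standard silylation of a secondary alcohol; the silyl ether keeps the C6 oxygen from taking the acyl group in step 20 and is released by fluoride in step 21.

Step 5
Reactants: 5 tert-butyl({(3S)-1-[4-(methoxymethoxy)phenyl]hex-5-en-3-yl}oxy)dimethylsilane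
Product: 6 (3S)-3-[(tert-butyldimethylsilyl)oxy]-5-[4-(methoxymethoxy)phenyl]pentanal
Conditions: O3, CH2Cl2, −78 °C, dosed to the end point; then PPh3
Reagents that add atoms: ozone, [O-][O+]=O
Why: Ozonolysis with reductive work-up cuts the terminal alkene to the aldehyde carbon that becomes C4; at −78 °C the monosubstituted alkene reacts far faster than the alkoxyarene. The β-silyloxy aldehyde is used at once.

Step 6
Reactants: 7 5-methoxybenzene-1,3-diol
Product: 8 1-methoxy-3,5-bis(methoxymethoxy)benzene
Conditions: NaH, MOMCl (2.4 equiv), DMF, 0 °C to rt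
Reagents that add atoms: chloromethyl methyl ether, COCCl
Why: Double O-alkylation of the resorcinol; the two acetal ethers are the directing groups for step 7.

Step 7
Reactants: 8 1-methoxy-3,5-bis(methoxymethoxy)benzene, 6 (3S)-3-[(tert-butyldimethylsilyl)oxy]-5-[4-(methoxymethoxy)phenyl]pentanal
Product: 10 (1RS,3S)-3-[(tert-butyldimethylsilyl)oxy]-1-[4-methoxy-2,6-bis(methoxymethoxy)phenyl]-5-[4-(methoxymethoxy)phenyl]pentan-1-ol, via aryllithium 9 (not isolated)
Conditions: n-BuLi (1.05 equiv), THF, 0 °C; then 6, −78 °C; H2O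
Reagents that add atoms: n-butyllithium, CCCC[Li] (supplies only the lithium of 9; nothing of it stays in 10)
Why: Directed ortho-lithiation: both acetal oxygens coordinate lithium, so the position between them is metalated, and the aryllithium adds to the aldehyde (ring A–C4 bond). The new carbinol centre is formed without control and is erased in step 8.

Step 8
Reactants: 10 (1RS,3S)-3-[(tert-butyldimethylsilyl)oxy]-1-[4-methoxy-2,6-bis(methoxymethoxy)phenyl]-5-[4-(methoxymethoxy)phenyl]pentan-1-ol
Product: 11 (3S)-3-[(tert-butyldimethylsilyl)oxy]-1-[4-methoxy-2,6-bis(methoxymethoxy)phenyl]-5-[4-(methoxymethoxy)phenyl]pentan-1-one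
Conditions: Dess–Martin periodinane, NaHCO3, CH2Cl2, 0 °C to rt
Reagents that add atoms: none
Why: Buffered Dess–Martin oxidation of the secondary benzylic alcohol; the ketone is the handle for telling the two ring A oxygens apart.

Step 9
Reactants: 11 (3S)-3-[(tert-butyldimethylsilyl)oxy]-1-[4-methoxy-2,6-bis(methoxymethoxy)phenyl]-5-[4-(methoxymethoxy)phenyl]pentan-1-one
Product: 12 (3S)-3-[(tert-butyldimethylsilyl)oxy]-1-[2-hydroxy-4-methoxy-6-(methoxymethoxy)phenyl]-5-[4-(methoxymethoxy)phenyl]pentan-1-one
Conditions: MgBr2·OEt2 (2.5 equiv), Et2O/toluene, 0 °C to rt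
Reagents that add atoms: none
Why: Chelation-assisted ether cleavage: magnesium bridges the carbonyl oxygen and one ortho acetal and bromide removes the methoxymethyl group. The resulting chelated magnesium phenoxide occupies the carbonyl, so the second ortho ether is not activated in the same way; the distal aryl MOM ether and the silyl ether have no chelating partner.

Step 10
Reactants: 12 (3S)-3-[(tert-butyldimethylsilyl)oxy]-1-[2-hydroxy-4-methoxy-6-(methoxymethoxy)phenyl]-5-[4-(methoxymethoxy)phenyl]pentan-1-one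
Product: 13 (3S)-3-[(tert-butyldimethylsilyl)oxy]-1-{2-[(tert-butyldimethylsilyl)oxy]-4-methoxy-6-(methoxymethoxy)phenyl}-5-[4-(methoxymethoxy)phenyl]pentan-1-one
Conditions: TBSCl, imidazole, DMAP (cat.), DMF, 40 °C
Reagents that add atoms: tert-butyldimethylsilyl chloride, CC(C)(C)[Si](C)(C)Cl
Why: Silylation of the hydrogen-bonded phenol; this is the only fluoride-labile aryl ether in the molecule and becomes the trigger of step 20.

Step 11
Reactants: 13 (3S)-3-[(tert-butyldimethylsilyl)oxy]-1-{2-[(tert-butyldimethylsilyl)oxy]-4-methoxy-6-(methoxymethoxy)phenyl}-5-[4-(methoxymethoxy)phenyl]pentan-1-one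
Product: 15 (1RS,3S)-3-[(tert-butyldimethylsilyl)oxy]-1-{2-[(tert-butyldimethylsilyl)oxy]-4-methoxy-6-(methoxymethoxy)phenyl}-5-[4-(methoxymethoxy)phenyl]pentyl acetate, via aluminium alkoxide 14 (not isolated)
Conditions: i-Bu2AlH, CH2Cl2, −78 °C; then pyridine, DMAP, Ac2O, −78 to 0 °C; filtration through Et3N-deactivated silica
Reagents that add atoms: diisobutylaluminium hydride, CC(C)C[AlH]CC(C)C (supplies only the aluminium of 14); acetic anhydride, CC(=O)OC(C)=O
Why: Hydride reduction to the aluminium alkoxide and its acetylation in the same flask (reductive acetylation of the Rychnovsky type). No free alkoxide sits next to the aryl silyl ether, so O-to-O silyl transfer is avoided. Both C4 epimers are used because C4 becomes trigonal in step 20.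

Step 12
Reactants: 16 (2E)-3-(4-hydroxyphenyl)prop-2-enoic acid
Product: 17 methoxymethyl (2E)-3-[4-(methoxymethoxy)phenyl]prop-2-enoate
Conditions: MOMCl (2.4 equiv), i-Pr2NEt, CH2Cl2, 0 °C to rt
Reagents that add atoms: chloromethyl methyl ether, COCCl
Why: Alkylation of carboxylate and phenoxide by the same reagent; the MOM ester is both reducible (step 14) and aminolysable (step 13).

Step 13
Reactants: 17 methoxymethyl (2E)-3-[4-(methoxymethoxy)phenyl]prop-2-enoate
Product: 18 (2E)-N-methoxy-3-[4-(methoxymethoxy)phenyl]-N-methylprop-2-enamide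
Conditions: MeNHOMe·HCl, i-PrMgCl, THF, −20 °C
Reagents that add atoms: N,O-dimethylhydroxylamine hydrochloride, CNOC.Cl
Why: Ester aminolysis by the chloromagnesium amide (Weinreb amide formation); attack at the acyl carbon is faster than conjugate addition.

Step 14
Reactants: 17 methoxymethyl (2E)-3-[4-(methoxymethoxy)phenyl]prop-2-enoate
Product: 19 (2E)-3-[4-(methoxymethoxy)phenyl]prop-2-en-1-ol
Conditions: i-Bu2AlH (2.5 equiv), CH2Cl2, −78 to 0 °C; aq. potassium sodium tartrate
Reagents that add atoms: none
Why: 1,2-Reduction of the unsaturated ester to the allylic alcohol by the aluminium hydride.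

Step 15
Reactants: 19 (2E)-3-[4-(methoxymethoxy)phenyl]prop-2-en-1-ol
Product: 20 methyl (2E)-3-[4-(methoxymethoxy)phenyl]prop-2-en-1-yl carbonate
Conditions: ClCO2Me, pyridine, CH2Cl2, 0 °C
Reagents that add atoms: methyl chloroformate, COC(=O)Cl
Why: O-acylation with the chloroformate; linear cinnamyl methyl carbonates are the standard electrophiles for iridium-catalysed allylation.

Step 16
Reactants: 20 methyl (2E)-3-[4-(methoxymethoxy)phenyl]prop-2-en-1-yl carbonate
Product: 21 dimethyl 2-{(1S)-1-[4-(methoxymethoxy)phenyl]prop-2-en-1-yl}propanedioate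
Conditions: [Ir(cod)Cl]2 (2 mol %), (Ra,Rc,Rc)-binaphthyl N,N-bis(1-phenylethyl)phosphoramidite (4 mol %), TBD (8 mol %), dimethyl malonate, THF, rt
Reagents that add atoms: dimethyl malonate, COC(=O)CC(=O)OC
Why: Iridium-catalysed branched-selective asymmetric allylic alkylation (Helmchen–Hartwig type). The cyclometalated iridium phosphoramidite complex ionises the carbonate and the malonate attacks the aryl-bearing terminus on the face left open by the ligand, which sets C1'. The methoxide released deprotonates the malonate, so no salt is added.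

Step 17
Reactants: 21 dimethyl 2-{(1S)-1-[4-(methoxymethoxy)phenyl]prop-2-en-1-yl}propanedioate
Product: 22 methyl (3R)-3-[4-(methoxymethoxy)phenyl]pent-4-enoate
Conditions: LiCl, H2O, DMSO, 150 °C
Reagents that add atoms: none
Why: Krapcho dealkoxycarbonylation under near-neutral conditions; the stereocentre is not acidic and the descriptor changes only because the substituent priorities change.

Step 18
Reactants: 22 methyl (3R)-3-[4-(methoxymethoxy)phenyl]pent-4-enoate
Product: 23 (3R)-3-[4-(methoxymethoxy)phenyl]pent-4-enoic acid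
Conditions: LiOH, THF/MeOH/H2O, rt; cold dilute HCl to pH 4
Reagents that add atoms: lithium hydroxide, [Li+].[OH-] (the hydroxide oxygen becomes the acid OH)
Why: Ester saponification; the β-stereocentre is untouched.

Step 19
Reactants: 23 (3R)-3-[4-(methoxymethoxy)phenyl]pent-4-enoic acid
Product: 24 (3R)-1-(1H-imidazol-1-yl)-3-[4-(methoxymethoxy)phenyl]pent-4-en-1-one
Conditions: CDI, CH2Cl2, rt
Reagents that add atoms: 1,1'-carbonyldiimidazole, O=C(n1ccnc1)n1ccnc1
Why: Acid activation through the mixed anhydride with loss of CO2; acyl imidazoles are the enolate precursors that tolerate fluoride in carbene catalysis.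

Step 20
Reactants: 15 (1RS,3S)-3-[(tert-butyldimethylsilyl)oxy]-1-{2-[(tert-butyldimethylsilyl)oxy]-4-methoxy-6-(methoxymethoxy)phenyl}-5-[4-(methoxymethoxy)phenyl]pentyl acetate, 24 (3R)-1-(1H-imidazol-1-yl)-3-[4-(methoxymethoxy)phenyl]pent-4-en-1-one
Product: 26 (3R,4R)-4-{(2S)-2-[(tert-butyldimethylsilyl)oxy]-4-[4-(methoxymethoxy)phenyl]butyl}-7-methoxy-5-(methoxymethoxy)-3-{(1S)-1-[4-(methoxymethoxy)phenyl]prop-2-en-1-yl}-3,4-dihydro-2H-chromen-2-one, via ortho-quinone methide 25 (not isolated)
Conditions: (5aR,10bS)-2-mesityl-5a,10b-dihydro-4H,6H-indeno[2,1-b][1,2,4]triazolo[4,3-d][1,4]oxazin-2-ium tetrafluoroborate (20 mol %), CsF (1.5 equiv), 18-crown-6, 4 Å sieves, THF, −20 °C to rt; 24 in 1.5-fold excess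
Reagents that add atoms: none
Why: Fluoride removes the single aryl silyl group of 15 and the phenoxide expels acetate to give ortho-quinone methide 25, while the carbene freed from the triazolium salt is acylated by 24 and the acyl azolium is deprotonated to the azolium enolate. The enolate carbon C3 adds to the methide carbon C4 (Michael addition) and the regenerated phenoxide closes on the acyl azolium by 6-exo-trig lactonisation, which releases the carbene; the closest known reaction type is the carbene-catalysed formal [4+2] annulation of fluoride-generated ortho-quinone methides with acyl imidazoles to dihydrocoumarins. C3 is controlled by the catalyst, whose indane wall leaves one enolate face open, and the antipode is chosen so that this is also the face preferred by the adjacent C1' centre. C4 is fixed in the same bond-forming event by the endo approach of the methide, oxygen towards the azolium, which gives the 3,4-cis lactone in this reaction class. The selectivity that matters is the configuration of C4 relative to the existing C6 and C1' centres, because C3 can still be corrected at lactone 27 and C4 cannot. The substrate helps in three ways: only one phenoxide can form, so the methide stays neutral and electrophilic; the C6 oxygen is silylated and cannot take the acyl group; and the para-methoxy and ortho-acetal oxygens make acetate loss fast at −20 °C, so the methide forms in the presence of excess enolate instead of accumulating and tautomerising to the vinylphenol.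

Step 21
Reactants: 26 (3R,4R)-4-{(2S)-2-[(tert-butyldimethylsilyl)oxy]-4-[4-(methoxymethoxy)phenyl]butyl}-7-methoxy-5-(methoxymethoxy)-3-{(1S)-1-[4-(methoxymethoxy)phenyl]prop-2-en-1-yl}-3,4-dihydro-2H-chromen-2-one
Product: 27 (3R,4R,6S)-4-[2-hydroxy-4-methoxy-6-(methoxymethoxy)phenyl]-6-{2-[4-(methoxymethoxy)phenyl]ethyl}-3-{(1S)-1-[4-(methoxymethoxy)phenyl]prop-2-en-1-yl}oxan-2-one
Conditions: Bu4NF (1.2 equiv), THF, 0 °C to rt; H2O
Reagents that add atoms: none
Why: Fluoride cleaves the secondary silyl ether and the C6 alkoxide attacks the aryl ester six atoms away, expelling the better leaving group, the ring A phenoxide (intramolecular transesterification); this forms O1–C2. No stereocentre is touched: the cis-3,4-dihydrocoumarin maps onto the oxan-2-one with the C3, C4 and C6 substituents all equatorial. C3 is still enolisable and can be equilibrated to this arrangement with base if an epimer is present.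

Step 22
Reactants: 27 (3R,4R,6S)-4-[2-hydroxy-4-methoxy-6-(methoxymethoxy)phenyl]-6-{2-[4-(methoxymethoxy)phenyl]ethyl}-3-{(1S)-1-[4-(methoxymethoxy)phenyl]prop-2-en-1-yl}oxan-2-one
Product: 28 (3R,4R,6S)-4-[4-methoxy-2,6-bis(methoxymethoxy)phenyl]-6-{2-[4-(methoxymethoxy)phenyl]ethyl}-3-{(1S)-1-[4-(methoxymethoxy)phenyl]prop-2-en-1-yl}oxan-2-one
Conditions: MOMCl, i-Pr2NEt, Bu4NI (cat.), CH2Cl2, 0 °C to rt
Reagents that add atoms: chloromethyl methyl ether, COCCl
Why: Phenol O-alkylation under amine base, which leaves the lactone α-centre alone. The phenol must be capped so that it cannot trap the C2 oxocarbenium ion in step 24, and ring A becomes symmetric for step 25.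

Step 23
Reactants: 28 (3R,4R,6S)-4-[4-methoxy-2,6-bis(methoxymethoxy)phenyl]-6-{2-[4-(methoxymethoxy)phenyl]ethyl}-3-{(1S)-1-[4-(methoxymethoxy)phenyl]prop-2-en-1-yl}oxan-2-one, 29 1-bromo-4-(methoxymethoxy)benzene
Product: 31 (2RS,3R,4R,6S)-4-[4-methoxy-2,6-bis(methoxymethoxy)phenyl]-2-[4-(methoxymethoxy)phenyl]-6-{2-[4-(methoxymethoxy)phenyl]ethyl}-3-{(1S)-1-[4-(methoxymethoxy)phenyl]prop-2-en-1-yl}oxan-2-ol, via 4-(methoxymethoxy)phenyllithium 30 (not isolated)
Conditions: 29, n-BuLi, THF, −78 °C; then 28, −78 °C; H2O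
Reagents that add atoms: n-butyllithium, CCCC[Li] (supplies only the lithium of 30; nothing of it stays in 31)
Why: Bromine–lithium exchange, then single addition of the aryllithium to the δ-lactone; the lithium hemiketal is stable at −78 °C, so a second addition does not follow (the lactone-to-lactol step of C-aryl glycoside synthesis).

Step 24
Reactants: 31 (2RS,3R,4R,6S)-4-[4-methoxy-2,6-bis(methoxymethoxy)phenyl]-2-[4-(methoxymethoxy)phenyl]-6-{2-[4-(methoxymethoxy)phenyl]ethyl}-3-{(1S)-1-[4-(methoxymethoxy)phenyl]prop-2-en-1-yl}oxan-2-ol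
Product: 32 (2S,3R,4R,6S)-4-[4-methoxy-2,6-bis(methoxymethoxy)phenyl]-2-[4-(methoxymethoxy)phenyl]-6-{2-[4-(methoxymethoxy)phenyl]ethyl}-3-{(1S)-1-[4-(methoxymethoxy)phenyl]prop-2-en-1-yl}oxane
Conditions: Et3SiH (5 equiv), Me3SiOTf (0.3 equiv), CH2Cl2, −78 °C
Reagents that add atoms: none
Why: Reductive deoxygenation of the hemiketal (Kishi-type): the aryl-stabilised oxocarbenium ion forms at −78 °C and the silane delivers hydride axially to the half-chair that holds the C3, C4 and C6 substituents equatorial. This puts the C2 aryl group equatorial (2,6-cis) and sets C2 as (S).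

Step 25
Reactants: 32 (2S,3R,4R,6S)-4-[4-methoxy-2,6-bis(methoxymethoxy)phenyl]-2-[4-(methoxymethoxy)phenyl]-6-{2-[4-(methoxymethoxy)phenyl]ethyl}-3-{(1S)-1-[4-(methoxymethoxy)phenyl]prop-2-en-1-yl}oxane
Product: 33 (2S,3R,4R,6S)-4-[3-iodo-4-methoxy-2,6-bis(methoxymethoxy)phenyl]-2-[4-(methoxymethoxy)phenyl]-6-{2-[4-(methoxymethoxy)phenyl]ethyl}-3-{(1S)-1-[4-(methoxymethoxy)phenyl]prop-2-en-1-yl}oxane
Conditions: NIS (1.05 equiv), MeCN, 0 °C, dark
Reagents that add atoms: N-iodosuccinimide, O=C1CCC(=O)N1I
Why: Electrophilic aromatic iodination; the trioxygenated ring A is far more nucleophilic than the mono-oxygenated rings or the vinyl group. Its two free positions are interchanged by rotation about the ring A–C4 bond, so one constitution results.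

Step 26
Reactants: 33 (2S,3R,4R,6S)-4-[3-iodo-4-methoxy-2,6-bis(methoxymethoxy)phenyl]-2-[4-(methoxymethoxy)phenyl]-6-{2-[4-(methoxymethoxy)phenyl]ethyl}-3-{(1S)-1-[4-(methoxymethoxy)phenyl]prop-2-en-1-yl}oxane, 18 (2E)-N-methoxy-3-[4-(methoxymethoxy)phenyl]-N-methylprop-2-enamide
Product: 35 (2E)-1-{3-[(2S,3R,4R,6S)-2-[4-(methoxymethoxy)phenyl]-6-{2-[4-(methoxymethoxy)phenyl]ethyl}-3-{(1S)-1-[4-(methoxymethoxy)phenyl]prop-2-en-1-yl}oxan-4-yl]-6-methoxy-2,4-bis(methoxymethoxy)phenyl}-3-[4-(methoxymethoxy)phenyl]prop-2-en-1-one, via ring A aryllithium 34 (not isolated)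
Conditions: t-BuLi (2.1 equiv), THF, −78 °C; then 18, −78 to −20 °C; H2O
Reagents that add atoms: tert-butyllithium, [Li]C(C)(C)C (supplies only the lithium of 34; nothing of it stays in 35)
Why: Iodine–lithium exchange is faster than any deprotonation at −78 °C, and the aryllithium, flanked by methoxy and acetal oxygens, adds 1,2 to the Weinreb amide. The chelated tetrahedral intermediate releases the enone only on work-up, so the chalcone is formed in one C–C bond construction.

Step 27
Reactants: 35 (2E)-1-{3-[(2S,3R,4R,6S)-2-[4-(methoxymethoxy)phenyl]-6-{2-[4-(methoxymethoxy)phenyl]ethyl}-3-{(1S)-1-[4-(methoxymethoxy)phenyl]prop-2-en-1-yl}oxan-4-yl]-6-methoxy-2,4-bis(methoxymethoxy)phenyl}-3-[4-(methoxymethoxy)phenyl]prop-2-en-1-one, 4 (3S)-1-[4-(methoxymethoxy)phenyl]hex-5-en-3-ol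
Product: 36 (2E)-1-{3-[(2S,3R,4R,6S)-3-{(1S,2E,5S)-5-hydroxy-1,7-bis[4-(methoxymethoxy)phenyl]hept-2-en-1-yl}-2-[4-(methoxymethoxy)phenyl]-6-{2-[4-(methoxymethoxy)phenyl]ethyl}oxan-4-yl]-6-methoxy-2,4-bis(methoxymethoxy)phenyl}-3-[4-(methoxymethoxy)phenyl]prop-2-en-1-one
Conditions: second-generation Hoveyda–Grubbs catalyst [RuCl2(H2IMes)(=CH-C6H4-2-O-i-Pr)] (10 mol %), 4 (4 equiv), CH2Cl2, 40 °C
Reagents that add atoms: none
Why: Olefin cross-metathesis between the branched terminal alkene and an excess of the unhindered homoallylic alcohol; the thermodynamically favoured (E)-alkene is expected, the conjugated chalcone alkene does not take part, and the free alcohol is tolerated. C5' arrives with 4.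

Step 28
Reactants: 36 (2E)-1-{3-[(2S,3R,4R,6S)-3-{(1S,2E,5S)-5-hydroxy-1,7-bis[4-(methoxymethoxy)phenyl]hept-2-en-1-yl}-2-[4-(methoxymethoxy)phenyl]-6-{2-[4-(methoxymethoxy)phenyl]ethyl}oxan-4-yl]-6-methoxy-2,4-bis(methoxymethoxy)phenyl}-3-[4-(methoxymethoxy)phenyl]prop-2-en-1-one
Product: 37 (2E)-1-{2,4-dihydroxy-3-[(2S,3R,4R,6S)-3-[(1S,2E,5S)-5-hydroxy-1,7-bis(4-hydroxyphenyl)hept-2-en-1-yl]-2-(4-hydroxyphenyl)-6-[2-(4-hydroxyphenyl)ethyl]oxan-4-yl]-6-methoxyphenyl}-3-(4-hydroxyphenyl)prop-2-en-1-one
Conditions: HCl (aq. 3 M)/MeOH/THF, 40 °C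
Reagents that add atoms: none
Why: Acid-catalysed acetal exchange removes all seven MOM ethers as dimethoxymethane; the conditions are those used for MOM-protected 2'-hydroxy-6'-methoxychalcones and should leave the enone, the (E)-alkene and the thermodynamically preferred all-equatorial ring as they are.

## Compound list

1 | methyl 3-(4-hydroxyphenyl)propanoate | COC(=O)CCc1ccc(O)cc1 | starting material
2 | methyl 3-[4-(methoxymethoxy)phenyl]propanoate | COC(=O)CCc1ccc(OCOC)cc1 | intermediate
3 | 3-[4-(methoxymethoxy)phenyl]propanal | O=CCCc1ccc(OCOC)cc1 | intermediate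
4 | (3S)-1-[4-(methoxymethoxy)phenyl]hex-5-en-3-ol | C=CC[C@@H](O)CCc1ccc(OCOC)cc1 | intermediate
5 | tert-butyl({(3S)-1-[4-(methoxymethoxy)phenyl]hex-5-en-3-yl}oxy)dimethylsilane | C=CC[C@@H](O[Si](C)(C)C(C)(C)C)CCc1ccc(OCOC)cc1 | intermediate
6 | (3S)-3-[(tert-butyldimethylsilyl)oxy]-5-[4-(methoxymethoxy)phenyl]pentanal | O=CC[C@@H](O[Si](C)(C)C(C)(C)C)CCc1ccc(OCOC)cc1 | intermediate
7 | 5-methoxybenzene-1,3-diol | COc1cc(O)cc(O)c1 | starting material
8 | 1-methoxy-3,5-bis(methoxymethoxy)benzene | COCOc1cc(OC)cc(OCOC)c1 | intermediate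
9 | [4-methoxy-2,6-bis(methoxymethoxy)phenyl]lithium | [Li]c1c(OCOC)cc(OC)cc1OCOC | intermediate (not isolated)
10 | (1RS,3S)-3-[(tert-butyldimethylsilyl)oxy]-1-[4-methoxy-2,6-bis(methoxymethoxy)phenyl]-5-[4-(methoxymethoxy)phenyl]pentan-1-ol | COCOc1cc(OC)cc(OCOC)c1C(O)C[C@H](CCc1ccc(OCOC)cc1)O[Si](C)(C)C(C)(C)C | intermediate
11 | (3S)-3-[(tert-butyldimethylsilyl)oxy]-1-[4-methoxy-2,6-bis(methoxymethoxy)phenyl]-5-[4-(methoxymethoxy)phenyl]pentan-1-one | COCOc1cc(OC)cc(OCOC)c1C(=O)C[C@H](CCc1ccc(OCOC)cc1)O[Si](C)(C)C(C)(C)C | intermediate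
12 | (3S)-3-[(tert-butyldimethylsilyl)oxy]-1-[2-hydroxy-4-methoxy-6-(methoxymethoxy)phenyl]-5-[4-(methoxymethoxy)phenyl]pentan-1-one | COCOc1cc(OC)cc(O)c1C(=O)C[C@H](CCc1ccc(OCOC)cc1)O[Si](C)(C)C(C)(C)C | intermediate
13 | (3S)-3-[(tert-butyldimethylsilyl)oxy]-1-{2-[(tert-butyldimethylsilyl)oxy]-4-methoxy-6-(methoxymethoxy)phenyl}-5-[4-(methoxymethoxy)phenyl]pentan-1-one | COCOc1cc(OC)cc(O[Si](C)(C)C(C)(C)C)c1C(=O)C[C@H](CCc1ccc(OCOC)cc1)O[Si](C)(C)C(C)(C)C | intermediate
14 | ({(1RS,3S)-3-[(tert-butyldimethylsilyl)oxy]-1-{2-[(tert-butyldimethylsilyl)oxy]-4-methoxy-6-(methoxymethoxy)phenyl}-5-[4-(methoxymethoxy)phenyl]pentyl}oxy)bis(2-methylpropyl)alumane | COCOc1cc(OC)cc(O[Si](C)(C)C(C)(C)C)c1C(O[Al](CC(C)C)CC(C)C)C[C@H](CCc1ccc(OCOC)cc1)O[Si](C)(C)C(C)(C)C | intermediate (not isolated)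
15 | (1RS,3S)-3-[(tert-butyldimethylsilyl)oxy]-1-{2-[(tert-butyldimethylsilyl)oxy]-4-methoxy-6-(methoxymethoxy)phenyl}-5-[4-(methoxymethoxy)phenyl]pentyl acetate | COCOc1cc(OC)cc(O[Si](C)(C)C(C)(C)C)c1C(OC(C)=O)C[C@H](CCc1ccc(OCOC)cc1)O[Si](C)(C)C(C)(C)C | intermediate
16 | (2E)-3-(4-hydroxyphenyl)prop-2-enoic acid | OC(=O)/C=C/c1ccc(O)cc1 | starting material
17 | methoxymethyl (2E)-3-[4-(methoxymethoxy)phenyl]prop-2-enoate | COCOC(=O)/C=C/c1ccc(OCOC)cc1 | intermediate
18 | (2E)-N-methoxy-3-[4-(methoxymethoxy)phenyl]-N-methylprop-2-enamide | CON(C)C(=O)/C=C/c1ccc(OCOC)cc1 | intermediate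
19 | (2E)-3-[4-(methoxymethoxy)phenyl]prop-2-en-1-ol | OC/C=C/c1ccc(OCOC)cc1 | intermediate
20 | methyl (2E)-3-[4-(methoxymethoxy)phenyl]prop-2-en-1-yl carbonate | COC(=O)OC/C=C/c1ccc(OCOC)cc1 | intermediate
21 | dimethyl 2-{(1S)-1-[4-(methoxymethoxy)phenyl]prop-2-en-1-yl}propanedioate | COC(=O)C(C(=O)OC)[C@H](C=C)c1ccc(OCOC)cc1 | intermediate
22 | methyl (3R)-3-[4-(methoxymethoxy)phenyl]pent-4-enoate | COC(=O)C[C@H](C=C)c1ccc(OCOC)cc1 | intermediate
23 | (3R)-3-[4-(methoxymethoxy)phenyl]pent-4-enoic acid | OC(=O)C[C@H](C=C)c1ccc(OCOC)cc1 | intermediate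
24 | (3R)-1-(1H-imidazol-1-yl)-3-[4-(methoxymethoxy)phenyl]pent-4-en-1-one | O=C(C[C@H](C=C)c1ccc(OCOC)cc1)n1ccnc1 | intermediate
25 | 6-{(3S)-3-[(tert-butyldimethylsilyl)oxy]-5-[4-(methoxymethoxy)phenyl]pentylidene}-3-methoxy-5-(methoxymethoxy)cyclohexa-2,4-dien-1-one | COCOC1=CC(OC)=CC(=O)C1=CC[C@H](CCc1ccc(OCOC)cc1)O[Si](C)(C)C(C)(C)C | intermediate (not isolated)
26 | (3R,4R)-4-{(2S)-2-[(tert-butyldimethylsilyl)oxy]-4-[4-(methoxymethoxy)phenyl]butyl}-7-methoxy-5-(methoxymethoxy)-3-{(1S)-1-[4-(methoxymethoxy)phenyl]prop-2-en-1-yl}-3,4-dihydro-2H-chromen-2-one | COc1cc2OC(=O)[C@@H]([C@H](C=C)c3ccc(OCOC)cc3)[C@@H](C[C@H](CCc3ccc(OCOC)cc3)O[Si](C)(C)C(C)(C)C)c2c(OCOC)c1 | intermediate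
27 | (3R,4R,6S)-4-[2-hydroxy-4-methoxy-6-(methoxymethoxy)phenyl]-6-{2-[4-(methoxymethoxy)phenyl]ethyl}-3-{(1S)-1-[4-(methoxymethoxy)phenyl]prop-2-en-1-yl}oxan-2-one | COc1cc(O)c([C@@H]2C[C@H](CCc3ccc(OCOC)cc3)OC(=O)[C@H]2[C@H](C=C)c2ccc(OCOC)cc2)c(OCOC)c1 | intermediate
28 | (3R,4R,6S)-4-[4-methoxy-2,6-bis(methoxymethoxy)phenyl]-6-{2-[4-(methoxymethoxy)phenyl]ethyl}-3-{(1S)-1-[4-(methoxymethoxy)phenyl]prop-2-en-1-yl}oxan-2-one | COc1cc(OCOC)c([C@@H]2C[C@H](CCc3ccc(OCOC)cc3)OC(=O)[C@H]2[C@H](C=C)c2ccc(OCOC)cc2)c(OCOC)c1 | intermediate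
29 | 1-bromo-4-(methoxymethoxy)benzene | COCOc1ccc(Br)cc1 | starting material
30 | [4-(methoxymethoxy)phenyl]lithium | [Li]c1ccc(OCOC)cc1 | intermediate (not isolated)
31 | (2RS,3R,4R,6S)-4-[4-methoxy-2,6-bis(methoxymethoxy)phenyl]-2-[4-(methoxymethoxy)phenyl]-6-{2-[4-(methoxymethoxy)phenyl]ethyl}-3-{(1S)-1-[4-(methoxymethoxy)phenyl]prop-2-en-1-yl}oxan-2-ol | COc1cc(OCOC)c([C@@H]2C[C@H](CCc3ccc(OCOC)cc3)OC(O)(c3ccc(OCOC)cc3)[C@H]2[C@H](C=C)c2ccc(OCOC)cc2)c(OCOC)c1 | intermediate
32 | (2S,3R,4R,6S)-4-[4-methoxy-2,6-bis(methoxymethoxy)phenyl]-2-[4-(methoxymethoxy)phenyl]-6-{2-[4-(methoxymethoxy)phenyl]ethyl}-3-{(1S)-1-[4-(methoxymethoxy)phenyl]prop-2-en-1-yl}oxane | COc1cc(OCOC)c([C@@H]2C[C@H](CCc3ccc(OCOC)cc3)O[C@H](c3ccc(OCOC)cc3)[C@H]2[C@H](C=C)c2ccc(OCOC)cc2)c(OCOC)c1 | intermediate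
33 | (2S,3R,4R,6S)-4-[3-iodo-4-methoxy-2,6-bis(methoxymethoxy)phenyl]-2-[4-(methoxymethoxy)phenyl]-6-{2-[4-(methoxymethoxy)phenyl]ethyl}-3-{(1S)-1-[4-(methoxymethoxy)phenyl]prop-2-en-1-yl}oxane | COc1cc(OCOC)c([C@@H]2C[C@H](CCc3ccc(OCOC)cc3)O[C@H](c3ccc(OCOC)cc3)[C@H]2[C@H](C=C)c2ccc(OCOC)cc2)c(OCOC)c1I | intermediate
34 | {3-[(2S,3R,4R,6S)-2-[4-(methoxymethoxy)phenyl]-6-{2-[4-(methoxymethoxy)phenyl]ethyl}-3-{(1S)-1-[4-(methoxymethoxy)phenyl]prop-2-en-1-yl}oxan-4-yl]-6-methoxy-2,4-bis(methoxymethoxy)phenyl}lithium | COc1cc(OCOC)c([C@@H]2C[C@H](CCc3ccc(OCOC)cc3)O[C@H](c3ccc(OCOC)cc3)[C@H]2[C@H](C=C)c2ccc(OCOC)cc2)c(OCOC)c1[Li] | intermediate (not isolated)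
35 | (2E)-1-{3-[(2S,3R,4R,6S)-2-[4-(methoxymethoxy)phenyl]-6-{2-[4-(methoxymethoxy)phenyl]ethyl}-3-{(1S)-1-[4-(methoxymethoxy)phenyl]prop-2-en-1-yl}oxan-4-yl]-6-methoxy-2,4-bis(methoxymethoxy)phenyl}-3-[4-(methoxymethoxy)phenyl]prop-2-en-1-one | COc1cc(OCOC)c([C@@H]2C[C@H](CCc3ccc(OCOC)cc3)O[C@H](c3ccc(OCOC)cc3)[C@H]2[C@H](C=C)c2ccc(OCOC)cc2)c(OCOC)c1C(=O)/C=C/c1ccc(OCOC)cc1 | intermediate
36 | (2E)-1-{3-[(2S,3R,4R,6S)-3-{(1S,2E,5S)-5-hydroxy-1,7-bis[4-(methoxymethoxy)phenyl]hept-2-en-1-yl}-2-[4-(methoxymethoxy)phenyl]-6-{2-[4-(methoxymethoxy)phenyl]ethyl}oxan-4-yl]-6-methoxy-2,4-bis(methoxymethoxy)phenyl}-3-[4-(methoxymethoxy)phenyl]prop-2-en-1-one | COc1cc(OCOC)c([C@@H]2C[C@H](CCc3ccc(OCOC)cc3)O[C@H](c3ccc(OCOC)cc3)[C@H]2[C@H](/C=C/C[C@@H](O)CCc2ccc(OCOC)cc2)c2ccc(OCOC)cc2)c(OCOC)c1C(=O)/C=C/c1ccc(OCOC)cc1 | intermediate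
37 | (2E)-1-{2,4-dihydroxy-3-[(2S,3R,4R,6S)-3-[(1S,2E,5S)-5-hydroxy-1,7-bis(4-hydroxyphenyl)hept-2-en-1-yl]-2-(4-hydroxyphenyl)-6-[2-(4-hydroxyphenyl)ethyl]oxan-4-yl]-6-methoxyphenyl}-3-(4-hydroxyphenyl)prop-2-en-1-one | COc1cc(O)c([C@@H]2C[C@H](CCc3ccc(O)cc3)O[C@H](c3ccc(O)cc3)[C@H]2[C@H](/C=C/C[C@@H](O)CCc2ccc(O)cc2)c2ccc(O)cc2)c(O)c1C(=O)/C=C/c1ccc(O)cc1 | target

## Step count and least certain steps

Total: 28 steps. Longest linear sequence: 19 steps (1–5, 7–11, 20–28).

**Step 20 (key step).** Two processes threaten it. The first is tautomerisation of the alkyl-substituted methide (hydrogen shift from C5) to the 2-alkenylphenol before the catalytic enolate traps it. The second is poor facial selectivity at C4 if the catalyst, the C1' centre and the methide geometry (its alkyl group must lie beside either the carbonyl or the acetal oxygen) do not cooperate. The fallback replaces the catalytic enolate by a stoichiometric, auxiliary-bound one. It sets out from acid 23 and acetate 15. Acid 23 is converted through its pivalic mixed anhydride and the lithium salt of the oxazolidinone into (4R)-4-benzyl-3-{(3R)-3-[4-(methoxymethoxy)phenyl]pent-4-enoyl}-1,3-oxazolidin-2-one F1. Its sodium enolate (NaN(SiMe3)2, THF, −78 °C) is present in excess when 15 is unmasked with Bu4N[Ph3SiF2], so the methide is captured as it forms. The phenoxide of the Michael adduct closes on the exocyclic imide carbonyl and releases the auxiliary. The fallback comes back to the route at 26. The auxiliary antipode is chosen by the same criterion as the catalyst (C4 correct), and C3 remains correctable at 27.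

**Step 9.** The likely failure is loss of the second ortho MOM group through the same magnesium chelate, or a stalled reaction. The fallback changes from selective cleavage to exhaustive cleavage followed by selective re-protection. It sets out from 11. Excess MgBr2·OEt2 removes both chelated ortho acetals (the distal aryl MOM ether has no chelating partner) to give (3S)-3-[(tert-butyldimethylsilyl)oxy]-1-(2,6-dihydroxy-4-methoxyphenyl)-5-[4-(methoxymethoxy)phenyl]pentan-1-one F2. Silylation with one equivalent of TBSCl and imidazole stops after one phenol, because the other stays hydrogen-bonded to the ketone, and gives (3S)-3-[(tert-butyldimethylsilyl)oxy]-1-{2-[(tert-butyldimethylsilyl)oxy]-6-hydroxy-4-methoxyphenyl}-5-[4-(methoxymethoxy)phenyl]pentan-1-one F3. MOMCl with i-Pr2NEt at 40 °C caps the remaining phenol, and the fallback comes back to the route at 13.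

**Step 24.** The likely failures are Lewis-acid cleavage or reductive demethoxylation of aryl MOM ethers competing with ionisation of the hemiketal, and loss of the C3 configuration through the cyclic enol ether. The fallback avoids the silyl triflate and silane. It sets out from 31, whose open hydroxy-ketone form is reduced with NaBH4 to (1RS,2R,3R,5S)-3-[4-methoxy-2,6-bis(methoxymethoxy)phenyl]-1,7-bis[4-(methoxymethoxy)phenyl]-2-{(1S)-1-[4-(methoxymethoxy)phenyl]prop-2-en-1-yl}heptane-1,5-diol F4. A catalytic amount of camphorsulfonic acid in CH2Cl2 at 0 °C ionises the 4-alkoxybenzylic alcohol, and the C6 hydroxyl closes the ring. Both C2 epimers of the diol converge under thermodynamic control on the all-equatorial ring, and the fallback comes back to the route at 32.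

**Step 28.** The likely failures are acid-promoted oxa-Michael closure of the 2'-hydroxychalcone to the flavanone and ionisation at the C2 benzylic ether while seven acetals are slowly removed. The fallback separates the deprotection from the enone. It sets out from iodide 33. Iodine–lithium exchange and quenching with N-methoxy-N-methylacetamide give 1-{3-[(2S,3R,4R,6S)-2-[4-(methoxymethoxy)phenyl]-6-{2-[4-(methoxymethoxy)phenyl]ethyl}-3-{(1S)-1-[4-(methoxymethoxy)phenyl]prop-2-en-1-yl}oxan-4-yl]-6-methoxy-2,4-bis(methoxymethoxy)phenyl}ethan-1-one F5. Cross-metathesis with 4 under the conditions of step 27 gives 1-{3-[(2S,3R,4R,6S)-3-{(1S,2E,5S)-5-hydroxy-1,7-bis[4-(methoxymethoxy)phenyl]hept-2-en-1-yl}-2-[4-(methoxymethoxy)phenyl]-6-{2-[4-(methoxymethoxy)phenyl]ethyl}oxan-4-yl]-6-methoxy-2,4-bis(methoxymethoxy)phenyl}ethan-1-one F6. Acid methanolysis, now with no enone present, gives 1-{2,4-dihydroxy-3-[(2S,3R,4R,6S)-3-[(1S,2E,5S)-5-hydroxy-1,7-bis(4-hydroxyphenyl)hept-2-en-1-yl]-2-(4-hydroxyphenyl)-6-[2-(4-hydroxyphenyl)ethyl]oxan-4-yl]-6-methoxyphenyl}ethan-1-one F7. Claisen–Schmidt condensation of F7 with 4-hydroxybenzaldehyde (excess KOH, EtOH/H2O, rt) forms the chalcone, and the fallback comes back to the route at 37.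

## Further compounds

F1 | step 20 | (4R)-4-benzyl-3-{(3R)-3-[4-(methoxymethoxy)phenyl]pent-4-enoyl}-1,3-oxazolidin-2-one | O=C1OC[C@@H](Cc2ccccc2)N1C(=O)C[C@H](C=C)c1ccc(OCOC)cc1
F2 | step 9 | (3S)-3-[(tert-butyldimethylsilyl)oxy]-1-(2,6-dihydroxy-4-methoxyphenyl)-5-[4-(methoxymethoxy)phenyl]pentan-1-one | COc1cc(O)c(C(=O)C[C@H](CCc2ccc(OCOC)cc2)O[Si](C)(C)C(C)(C)C)c(O)c1
F3 | step 9 | (3S)-3-[(tert-butyldimethylsilyl)oxy]-1-{2-[(tert-butyldimethylsilyl)oxy]-6-hydroxy-4-methoxyphenyl}-5-[4-(methoxymethoxy)phenyl]pentan-1-one | COc1cc(O)c(C(=O)C[C@H](CCc2ccc(OCOC)cc2)O[Si](C)(C)C(C)(C)C)c(O[Si](C)(C)C(C)(C)C)c1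
F4 | step 24 | (1RS,2R,3R,5S)-3-[4-methoxy-2,6-bis(methoxymethoxy)phenyl]-1,7-bis[4-(methoxymethoxy)phenyl]-2-{(1S)-1-[4-(methoxymethoxy)phenyl]prop-2-en-1-yl}heptane-1,5-diol | COc1cc(OCOC)c([C@H](C[C@H](CCc2ccc(OCOC)cc2)O)[C@H]([C@H](C=C)c2ccc(OCOC)cc2)C(O)c2ccc(OCOC)cc2)c(OCOC)c1
F5 | step 28 | 1-{3-[(2S,3R,4R,6S)-2-[4-(methoxymethoxy)phenyl]-6-{2-[4-(methoxymethoxy)phenyl]ethyl}-3-{(1S)-1-[4-(methoxymethoxy)phenyl]prop-2-en-1-yl}oxan-4-yl]-6-methoxy-2,4-bis(methoxymethoxy)phenyl}ethan-1-one | COc1cc(OCOC)c([C@@H]2C[C@H](CCc3ccc(OCOC)cc3)O[C@H](c3ccc(OCOC)cc3)[C@H]2[C@H](C=C)c2ccc(OCOC)cc2)c(OCOC)c1C(C)=O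
F6 | step 28 | 1-{3-[(2S,3R,4R,6S)-3-{(1S,2E,5S)-5-hydroxy-1,7-bis[4-(methoxymethoxy)phenyl]hept-2-en-1-yl}-2-[4-(methoxymethoxy)phenyl]-6-{2-[4-(methoxymethoxy)phenyl]ethyl}oxan-4-yl]-6-methoxy-2,4-bis(methoxymethoxy)phenyl}ethan-1-one | COc1cc(OCOC)c([C@@H]2C[C@H](CCc3ccc(OCOC)cc3)O[C@H](c3ccc(OCOC)cc3)[C@H]2[C@H](/C=C/C[C@@H](O)CCc2ccc(OCOC)cc2)c2ccc(OCOC)cc2)c(OCOC)c1C(C)=O
F7 | step 28 | 1-{2,4-dihydroxy-3-[(2S,3R,4R,6S)-3-[(1S,2E,5S)-5-hydroxy-1,7-bis(4-hydroxyphenyl)hept-2-en-1-yl]-2-(4-hydroxyphenyl)-6-[2-(4-hydroxyphenyl)ethyl]oxan-4-yl]-6-methoxyphenyl}ethan-1-one | COc1cc(O)c([C@@H]2C[C@H](CCc3ccc(O)cc3)O[C@H](c3ccc(O)cc3)[C@H]2[C@H](/C=C/C[C@@H](O)CCc2ccc(O)cc2)c2ccc(O)cc2)c(O)c1C(C)=O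
A1 | alternative 1 | ring A acetophenone carrying the complete tetrahydropyran and the MOM-protected side chain | COc1cc(O)c([C@@H]2C[C@H](CCc3ccc(OCOC)cc3)O[C@H](c3ccc(OCOC)cc3)[C@H]2[C@H](/C=C/C[C@@H](OCOC)CCc2ccc(OCOC)cc2)c2ccc(OCOC)cc2)c(O)c1C(C)=O
A2 | alternative 2 | all-equatorial tetrahydropyran with ring A on C4, a vinyl group on C1' and five tert-butyldimethylsilyl ethers | COc1cc(O[Si](C)(C)C(C)(C)C)c([C@@H]2C[C@H](CCc3ccc(O[Si](C)(C)C(C)(C)C)cc3)O[C@H](c3ccc(O[Si](C)(C)C(C)(C)C)cc3)[C@H]2[C@H](C=C)c2ccc(O[Si](C)(C)C(C)(C)C)cc2)c(O[Si](C)(C)C(C)(C)C)c1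
A3 | alternative 3 | all-equatorial tetrahydropyran with ring A as its diacetate and a vinyl group on C1' | COc1cc(OC(C)=O)c([C@@H]2C[C@H](CCc3ccc(OCOC)cc3)O[C@H](c3ccc(OCOC)cc3)[C@H]2[C@H](C=C)c2ccc(OCOC)cc2)c(OC(C)=O)c1
A4 | alternative 3 | racemic 1-[4-(methoxymethoxy)phenyl]prop-2-en-1-ol | C=CC(O)c1ccc(OCOC)cc1
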